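**Plan**

Cuts, in retrosynthetic order: the C=CH2 bond (from a ketone); the CMe2–CH(ring fusion) bond of the seven-membered ring; the acyl–cyclopentene C–C bond; the lactone (butenolide C=C and C–O); last the quaternary C–CH bond to the side chain.
Enabling feature: in the seven-membered ring the CMe2 carbon is bonded to one ring-fusion CH and the =CH2-bearing carbon to the other. With that carbon as C=O, the fusion bond is the α,β-bond of a 1-acylcyclopentene and the CMe2 carbon is the tertiary radical of an isopropenyl group at the end of the acyl chain.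
Forward: the cyclopentene is bought; the quaternary carbon and side-chain methine come from an Ireland–Claisen rearrangement; the lactone ring is built and oxygenated on the vinyl iodide; the acyl chain is joined by CrCl2/NiCl2 coupling; the seven-membered ring is closed last by Fe(acac)3/PhSiH3 radical cyclisation; methylenation finishes.
Stereochemistry: CBS reduction sets one carbinol, which the Claisen step transfers to the quaternary carbon and its neighbour; lactone C4 comes from CuH reduction (ligand and substrate matched) and C3–O trans from enolate hydroxylation; both ring-fusion centres arise in the key step under control of the quaternary carbon.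

Key step: step 14

Assumption: the silyl-protected hydroxy acid used in step 3 is taken as a catalogue compound.

**Route**

Step 1
Reactants: 1 3-methylcyclopent-2-en-1-one
Product: 2 2-iodo-3-methylcyclopent-2-en-1-one
Conditions: I2, K2CO3, DMAP (cat.), THF/H2O (1:1), rt
Reagents that add atoms: iodine, II
Why: Baylis–Hillman-type α-iodination of an enone (conjugate addition of DMAP, iodination of the enolate, elimination) should place iodine at C2 only.

Step 2
Reactants: 2 2-iodo-3-methylcyclopent-2-en-1-one
Product: 3 (S)-2-iodo-3-methylcyclopent-2-en-1-ol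
Conditions: (R)-2-methyl-CBS-oxazaborolidine (15 mol %), BH3·SMe2, THF, −20 °C; MeOH quench
Reagents that add atoms: none
Why: Corey–Bakshi–Shibata reduction in which the iodoalkenyl carbon acts as the large group, so the (R)-catalyst should deliver hydride to give the (S)-carbinol, the centre later transferred to carbon.

Step 3
Reactants: 3 (S)-2-iodo-3-methylcyclopent-2-en-1-ol; 4 3-[(tert-butyldiphenylsilyl)oxy]propanoic acid
Product: 5 (S)-2-iodo-3-methylcyclopent-2-en-1-yl 3-[(tert-butyldiphenylsilyl)oxy]propanoate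
Conditions: DCC, DMAP (cat.), CH2Cl2, 0 °C to rt
Reagents that add atoms: none
Why: Steglich esterification of a secondary allylic alcohol; the bulky, non-chelating silyl ether is chosen to keep the later enolate geometry kinetic.

Step 4
Reactants: 5 (S)-2-iodo-3-methylcyclopent-2-en-1-yl 3-[(tert-butyldiphenylsilyl)oxy]propanoate
Product: 8 (2R)-3-[(tert-butyldiphenylsilyl)oxy]-2-[(1S)-2-iodo-1-methylcyclopent-2-en-1-yl]propanoic acid, via silyl ketene acetal 6 (not isolated), via trimethylsilyl ester 7 (not isolated)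
Conditions: LiN(i-Pr)2, Me3SiCl/Et3N (internal quench), THF, −78 °C, then 65 °C; 1 M HCl work-up
Reagents that add atoms: none
Why: Ireland–Claisen rearrangement: kinetic enolisation with internal silyl quench should give the (E)-silyl ketene acetal before silanolate can be eliminated, and the chair transition state (the boat would put OSiMe3 against the C2 iodine and the CH2OSi group under the ring) transfers the carbinol configuration suprafacially to the new quaternary carbon and fixes the adjacent methine.

Step 5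
Reactants: 8 (2R)-3-[(tert-butyldiphenylsilyl)oxy]-2-[(1S)-2-iodo-1-methylcyclopent-2-en-1-yl]propanoic acid
Product: 11 (3R)-4-[(tert-butyldiphenylsilyl)oxy]-1-hydroxy-3-[(1S)-2-iodo-1-methylcyclopent-2-en-1-yl]butan-2-one, via acid chloride 9 (not isolated), via silylated keto ester 10 (not isolated)
Conditions: (COCl)2, DMF (cat.), CH2Cl2, 0 °C to rt; then (Me3SiO)2C=CH(OSiMe3), SnCl4 (cat.), neat, rt to 60 °C; then 0.5 M HCl, dioxane, 50 °C
Reagents that add atoms: tris(trimethylsilyloxy)ethylene, C[Si](C)(C)OC=C(O[Si](C)(C)C)O[Si](C)(C)C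
Why: Wissner hydroxymethyl ketone synthesis (C-acylation of the ketene tris(silyl) acetal, then hydrolysis and decarboxylation of the β-keto acid); no base is present, so the hindered α-methine should keep its configuration.

Step 6
Reactants: 11 (3R)-4-[(tert-butyldiphenylsilyl)oxy]-1-hydroxy-3-[(1S)-2-iodo-1-methylcyclopent-2-en-1-yl]butan-2-one
Product: 13 4-{(1R)-2-[(tert-butyldiphenylsilyl)oxy]-1-[(1S)-2-iodo-1-methylcyclopent-2-en-1-yl]ethyl}furan-2(5H)-one, via acyl ylide 12 (not isolated)
Conditions: Ph3P=C=C=O, Et3N (cat.), toluene, 90 °C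
Reagents that add atoms: (triphenylphosphoranylidene)ketene, O=C=C=P(c1ccccc1)(c1ccccc1)c1ccccc1
Why: Bestmann butenolide annulation: the primary alcohol adds to the ketenylidene ylide and the ester ylide closes by intramolecular Wittig reaction onto the ketone, as in the cardenolide series, forming the lactone ring.

Step 7
Reactants: 13 4-{(1R)-2-[(tert-butyldiphenylsilyl)oxy]-1-[(1S)-2-iodo-1-methylcyclopent-2-en-1-yl]ethyl}furan-2(5H)-one
Product: 14 (4R)-4-{(1R)-2-[(tert-butyldiphenylsilyl)oxy]-1-[(1S)-2-iodo-1-methylcyclopent-2-en-1-yl]ethyl}oxolan-2-one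
Conditions: Cu(OAc)2 (5 mol %), (R)-p-tol-BINAP (5 mol %), (EtO)2MeSiH, t-BuOH, toluene, 0 °C to rt
Reagents that add atoms: none
Why: Buchwald-type asymmetric CuH 1,4-reduction of a β-substituted butenolide; hydride should add to C4 anti to the quaternary cyclopentyl group in the A(1,3)-minimised rotamer, and the ligand enantiomer is taken as the one matched with this bias (its sense is an assumption to be checked).

Step 8
Reactants: 14 (4R)-4-{(1R)-2-[(tert-butyldiphenylsilyl)oxy]-1-[(1S)-2-iodo-1-methylcyclopent-2-en-1-yl]ethyl}oxolan-2-one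
Product: 16 (3S,4R)-4-{(1R)-2-[(tert-butyldiphenylsilyl)oxy]-1-[(1S)-2-iodo-1-methylcyclopent-2-en-1-yl]ethyl}-3-hydroxyoxolan-2-one, via potassium enolate 15 (not isolated)
Conditions: KN(SiMe3)2, THF, −78 °C; then 2-(phenylsulfonyl)-3-phenyloxaziridine, −78 °C; NH4Cl (aq)
Reagents that add atoms: 2-(phenylsulfonyl)-3-phenyloxaziridine, O=S(=O)(c1ccccc1)N1OC1c1ccccc1
Why: Davis enolate hydroxylation; the oxidant should approach the lactone enolate anti to the branched C4 substituent and give the trans 3-hydroxy lactone.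

Step 9
Reactants: 16 (3S,4R)-4-{(1R)-2-[(tert-butyldiphenylsilyl)oxy]-1-[(1S)-2-iodo-1-methylcyclopent-2-en-1-yl]ethyl}-3-hydroxyoxolan-2-one
Product: 18 (3S,4R)-4-{(1R)-2-(acetyloxy)-1-[(1S)-2-iodo-1-methylcyclopent-2-en-1-yl]ethyl}-2-oxooxolan-3-yl acetate, via diol 17 (not isolated)
Conditions: Bu4NF, AcOH, THF, 0 °C to rt; then Ac2O, pyridine, DMAP (cat.), CH2Cl2, 0 °C
Reagents that add atoms: acetic anhydride, CC(=O)OC(C)=O
Why: Buffered fluoride desilylation followed at once by acetylation should cap both hydroxyls before the primary one can translactonise.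

Step 10
Reactants: 19 methyl 5-oxohexanoate
Product: 20 methyl 5-methylhex-5-enoate
Conditions: Ph3PCH3Br, KOt-Bu, THF, 0 °C to rt
Reagents that add atoms: methyltriphenylphosphonium bromide, C[P+](c1ccccc1)(c1ccccc1)c1ccccc1.[Br-]
Why: Wittig methylenation; the ketone reacts much faster than the ester.

Step 11
Reactants: 20 methyl 5-methylhex-5-enoate
Product: 21 5-methylhex-5-enal
Conditions: i-Bu2AlH (1.05 equiv), CH2Cl2, −78 °C; potassium sodium tartrate (aq) work-up
Reagents that add atoms: none
Why: Partial reduction of an ester, stopped at the aluminium hemiacetal at low temperature.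

Step 12
Reactants: 18 (3S,4R)-4-{(1R)-2-(acetyloxy)-1-[(1S)-2-iodo-1-methylcyclopent-2-en-1-yl]ethyl}-2-oxooxolan-3-yl acetate; 21 5-methylhex-5-enal
Product: 22 (3S,4R)-4-{(1R)-2-(acetyloxy)-1-[(1S)-2-(1-hydroxy-5-methylhex-5-en-1-yl)-1-methylcyclopent-2-en-1-yl]ethyl}-2-oxooxolan-3-yl acetate (both carbinol epimers)
Conditions: CrCl2 (4 equiv), NiCl2 (2 mol %), DMSO, rt
Reagents that add atoms: none
Why: Nozaki–Hiyama–Kishi coupling (oxidative addition of the hindered vinyl iodide to zerovalent nickel, transmetalation to chromium, addition to the aldehyde) tolerates the lactone and acetates; the new carbinol centre is removed in step 13.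

Step 13
Reactants: 22 (3S,4R)-4-{(1R)-2-(acetyloxy)-1-[(1S)-2-(1-hydroxy-5-methylhex-5-en-1-yl)-1-methylcyclopent-2-en-1-yl]ethyl}-2-oxooxolan-3-yl acetate
Product: 23 (3S,4R)-4-{(1R)-2-(acetyloxy)-1-[(1S)-1-methyl-2-(5-methylhex-5-enoyl)cyclopent-2-en-1-yl]ethyl}-2-oxooxolan-3-yl acetate
Conditions: Dess–Martin periodinane, NaHCO3, CH2Cl2, 0 °C to rt
Reagents that add atoms: none
Why: Dess–Martin oxidation of an allylic alcohol to the enone under buffered, non-epimerising conditions.

Step 14
Reactants: 23 (3S,4R)-4-{(1R)-2-(acetyloxy)-1-[(1S)-1-methyl-2-(5-methylhex-5-enoyl)cyclopent-2-en-1-yl]ethyl}-2-oxooxolan-3-yl acetate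
Product: 24 (3S,4R)-4-{(1R)-2-(acetyloxy)-1-[cis-fused 1,4,4-trimethyl-8-oxodecahydroazulen-1-yl]ethyl}-2-oxooxolan-3-yl acetate (ring-fusion hydrogens cis to each other and to the side chain; 1-methyl on the opposite face)
Conditions: Fe(acac)3 (30 mol %), PhSiH3 (slow addition), EtOH/(CH2OH)2 (5:1), 0.01 M, 50 °C
Reagents that add atoms: none
Why: Fe(acac)3 and PhSiH3 form a trivalent iron hydride that transfers a hydrogen atom to the CH2 terminus of the isopropenyl group (the electron-rich alkene; the enone is a poor acceptor), the tertiary radical adds to the β-carbon of the cyclopentenyl ketone, and the α-keto radical is reduced by divalent iron to an enolate that the alcohol protonates. The closest known reaction type is the intramolecular iron-mediated reductive olefin coupling (hydrogen-atom-transfer Giese cyclisation) used to make quaternary carbons next to ring-fusion centres. The seven-membered ring closes in the 7-endo-trig mode with the ketone inside the new ring, in the s-trans enone conformer that the quaternary neighbour enforces. The CMe2–CH centre is set by approach of the tethered radical to the cyclopentene face anti to the branched side chain on the adjacent quaternary carbon (syn to its methyl group). The second ring-fusion centre is set by protonation of the enolate on the side-chain face, which gives the cis-fused ketone with the ring carbonyl carbon anti to that side chain, the arrangement also expected to be favoured at equilibrium. The step needs hydrogen-atom transfer to the 1,1-disubstituted alkene only and β- rather than α- or O-attack, both secured by the polarity match of a nucleophilic tertiary radical with the enone β-carbon, while slow silane addition keeps the hydride concentration low so that the radical is not reduced before it cyclises.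

Step 15
Reactants: 24 (3S,4R)-4-{(1R)-2-(acetyloxy)-1-[cis-fused 1,4,4-trimethyl-8-oxodecahydroazulen-1-yl]ethyl}-2-oxooxolan-3-yl acetate
Product: 25 CNP0234964.1 (target)
Conditions: Zn, CH2Br2, TiCl4, THF/CH2Cl2, 0 °C to rt
Reagents that add atoms: dibromomethane, BrCBr
Why: Takai–Lombardo methylenation is non-basic, so the epimerisable ring-fusion centre next to the ketone should be kept, and lactone and acetates are not attacked.

**Compound list**

1 | 3-methylcyclopent-2-en-1-one | CC1=CC(=O)CC1 | starting material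
2 | 2-iodo-3-methylcyclopent-2-en-1-one | CC1=C(I)C(=O)CC1 | intermediate
3 | (S)-2-iodo-3-methylcyclopent-2-en-1-ol | O[C@H]1CCC(C)=C1I | intermediate
4 | 3-[(tert-butyldiphenylsilyl)oxy]propanoic acid | OC(=O)CCO[Si](c1ccccc1)(c1ccccc1)C(C)(C)C | starting material
5 | (S)-2-iodo-3-methylcyclopent-2-en-1-yl 3-[(tert-butyldiphenylsilyl)oxy]propanoate | O=C(CCO[Si](c1ccccc1)(c1ccccc1)C(C)(C)C)O[C@H]1CCC(C)=C1I | intermediate
6 | (E)-O-trimethylsilyl ketene acetal of 5 (CH2OSi cis to the allylic oxygen; not isolated) | C[Si](C)(C)O/C(=C/CO[Si](c1ccccc1)(c1ccccc1)C(C)(C)C)O[C@H]1CCC(C)=C1I | intermediate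
7 | trimethylsilyl ester of 8 (not isolated) | IC1=CCC[C@@]1(C)[C@H](CO[Si](c1ccccc1)(c1ccccc1)C(C)(C)C)C(=O)O[Si](C)(C)C | intermediate
8 | (2R)-3-[(tert-butyldiphenylsilyl)oxy]-2-[(1S)-2-iodo-1-methylcyclopent-2-en-1-yl]propanoic acid | IC1=CCC[C@@]1(C)[C@H](CO[Si](c1ccccc1)(c1ccccc1)C(C)(C)C)C(O)=O | intermediate
9 | acid chloride of 8 (not isolated) | IC1=CCC[C@@]1(C)[C@H](CO[Si](c1ccccc1)(c1ccccc1)C(C)(C)C)C(Cl)=O | intermediate
10 | trimethylsilyl 3-oxo-2-(trimethylsilyloxy)butanoate bearing the side chain of 8 at C4 (C2 epimers; not isolated) | IC1=CCC[C@@]1(C)[C@H](CO[Si](c1ccccc1)(c1ccccc1)C(C)(C)C)C(=O)C(O[Si](C)(C)C)C(=O)O[Si](C)(C)C | intermediate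
11 | (3R)-4-[(tert-butyldiphenylsilyl)oxy]-1-hydroxy-3-[(1S)-2-iodo-1-methylcyclopent-2-en-1-yl]butan-2-one | IC1=CCC[C@@]1(C)[C@H](CO[Si](c1ccccc1)(c1ccccc1)C(C)(C)C)C(=O)CO | intermediate
12 | (triphenylphosphoranylidene)acetate ester of 11 (not isolated) | IC1=CCC[C@@]1(C)[C@H](CO[Si](c1ccccc1)(c1ccccc1)C(C)(C)C)C(=O)COC(=O)C=P(c1ccccc1)(c1ccccc1)c1ccccc1 | intermediate
13 | 4-{(1R)-2-[(tert-butyldiphenylsilyl)oxy]-1-[(1S)-2-iodo-1-methylcyclopent-2-en-1-yl]ethyl}furan-2(5H)-one | IC1=CCC[C@@]1(C)[C@H](CO[Si](c1ccccc1)(c1ccccc1)C(C)(C)C)C1=CC(=O)OC1 | intermediate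
14 | (4R)-4-{(1R)-2-[(tert-butyldiphenylsilyl)oxy]-1-[(1S)-2-iodo-1-methylcyclopent-2-en-1-yl]ethyl}oxolan-2-one | IC1=CCC[C@@]1(C)[C@H](CO[Si](c1ccccc1)(c1ccccc1)C(C)(C)C)[C@@H]1COC(=O)C1 | intermediate
15 | potassium enolate of 14 (not isolated) | IC1=CCC[C@@]1(C)[C@H](CO[Si](c1ccccc1)(c1ccccc1)C(C)(C)C)[C@@H]1COC([O-])=C1.[K+] | intermediate
16 | (3S,4R)-4-{(1R)-2-[(tert-butyldiphenylsilyl)oxy]-1-[(1S)-2-iodo-1-methylcyclopent-2-en-1-yl]ethyl}-3-hydroxyoxolan-2-one | IC1=CCC[C@@]1(C)[C@H](CO[Si](c1ccccc1)(c1ccccc1)C(C)(C)C)[C@@H]1COC(=O)[C@H]1O | intermediate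
17 | (3S,4R)-3-hydroxy-4-{(1R)-2-hydroxy-1-[(1S)-2-iodo-1-methylcyclopent-2-en-1-yl]ethyl}oxolan-2-one (not isolated) | IC1=CCC[C@@]1(C)[C@H](CO)[C@@H]1COC(=O)[C@H]1O | intermediate
18 | (3S,4R)-4-{(1R)-2-(acetyloxy)-1-[(1S)-2-iodo-1-methylcyclopent-2-en-1-yl]ethyl}-2-oxooxolan-3-yl acetate | IC1=CCC[C@@]1(C)[C@H](COC(C)=O)[C@@H]1COC(=O)[C@H]1OC(C)=O | intermediate
19 | methyl 5-oxohexanoate | CC(=O)CCCC(=O)OC | starting material
20 | methyl 5-methylhex-5-enoate | C=C(C)CCCC(=O)OC | intermediate
21 | 5-methylhex-5-enal | C=C(C)CCCC=O | intermediate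
22 | allylic alcohol from 18 and 21 (both carbinol epimers) | C=C(C)CCCC(O)C1=CCC[C@@]1(C)[C@H](COC(C)=O)[C@@H]1COC(=O)[C@H]1OC(C)=O | intermediate
23 | dienone: 1-acylcyclopentene bearing the 5-methylhex-5-enoyl chain | C=C(C)CCCC(=O)C1=CCC[C@@]1(C)[C@H](COC(C)=O)[C@@H]1COC(=O)[C@H]1OC(C)=O | intermediate
24 | cis-fused 8-oxo-decahydroazulene (ring-fusion H atoms cis to the side chain) | O=C1CCCC(C)(C)[C@@H]2CC[C@@](C)([C@H](COC(C)=O)[C@@H]3COC(=O)[C@H]3OC(C)=O)[C@H]12 | intermediate
25 | CNP0234964.1 | C=C1CCCC(C)(C)[C@@H]2CC[C@@](C)([C@H](COC(C)=O)[C@@H]3COC(=O)[C@H]3OC(C)=O)[C@H]12 | target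

**Step count and risks**

Total step count: 15. Longest linear sequence: 13 steps (steps 1–9 and 12–15).

Steps most likely to fail:

1. Step 14. The tertiary radical may be reduced to an isopropyl group before the slow 7-endo closure, or may add to the cyclopentene face syn to the side chain. The fallback sets out from 23 and comes back at 24. Markovnikov hydration of the isopropenyl group of 23 with Co(acac)2, PhSiH3 and O2 in i-PrOH should give the tertiary alcohol F1. Acylation with (COCl)2 followed by aqueous CsHCO3 should give the cesium tert-alkyl oxalate F2. Irradiation with blue light and Ir[dF(CF3)ppy]2(dtbbpy)PF6 in DME/DMF/H2O generates the same tertiary radical by double decarboxylation under redox-neutral conditions with no hydride donor present, so cyclisation onto the enone has no competitor; reduction of the α-keto radical by the reduced photocatalyst and protonation should then give 24.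

2. Step 4. Silanolate may be lost by β-elimination from the ester enolate, or the rearrangement may leak through the boat transition state and erode the configuration of the side-chain methine. The fallback sets out from 3 and comes back at 8. Acetylation of 3 gives the acetate F3, whose Ireland–Claisen rearrangement gives the acid F4 with only the quaternary centre, which is fixed by suprafacial transfer whatever the transition-state shape. Activation with t-BuCOCl/Et3N and reaction with lithiated (S)-4-benzyloxazolidin-2-one gives the imide F5. Its titanium enolate (TiCl4, i-Pr2NEt) with s-trioxane gives the hydroxymethyl imide F6 under auxiliary control. Silylation (t-BuPh2SiCl, imidazole) gives the silyl ether F7, and LiOH/H2O2 cleaves the auxiliary to give 8.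

3. Step 5. The methine α to the new ketone may epimerise, and the silyl ether may be lost, during acidic hydrolysis and decarboxylation; acylation of the ketene acetal by the hindered acid chloride may also be slow. The fallback sets out from 8 and comes back at 13, bypassing 11. The acid chloride of 8 with CH2N2 gives the diazoketone F8. O–H insertion with (EtO)2P(O)CH2CO2H under Cu(acac)2 catalysis gives the phosphonoacetate F9. Intramolecular Horner–Wadsworth–Emmons closure (LiCl, i-Pr2NEt, MeCN) then gives butenolide 13 under nearly neutral conditions.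

**Further compounds**

F1 | step 14 | tertiary alcohol from hydration of the isopropenyl group of 23 | CC(C)(O)CCCC(=O)C1=CCC[C@@]1(C)[C@H](COC(C)=O)[C@@H]1COC(=O)[C@H]1OC(C)=O
F2 | step 14 | cesium tert-alkyl oxalate of F1 | [Cs+].[O-]C(=O)C(=O)OC(C)(C)CCCC(=O)C1=CCC[C@@]1(C)[C@H](COC(C)=O)[C@@H]1COC(=O)[C@H]1OC(C)=O
F3 | step 4 | (S)-2-iodo-3-methylcyclopent-2-en-1-yl acetate | CC(=O)O[C@H]1CCC(C)=C1I
F4 | step 4 | 2-[(1S)-2-iodo-1-methylcyclopent-2-en-1-yl]acetic acid | IC1=CCC[C@@]1(C)CC(O)=O
F5 | step 4 | (S)-4-benzyl-3-{2-[(1S)-2-iodo-1-methylcyclopent-2-en-1-yl]acetyl}oxazolidin-2-one | IC1=CCC[C@@]1(C)CC(=O)N1C(=O)OC[C@@H]1Cc1ccccc1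
F6 | step 4 | (S)-4-benzyl-3-{(2R)-3-hydroxy-2-[(1S)-2-iodo-1-methylcyclopent-2-en-1-yl]propanoyl}oxazolidin-2-one | IC1=CCC[C@@]1(C)[C@H](CO)C(=O)N1C(=O)OC[C@@H]1Cc1ccccc1
F7 | step 4 | tert-butyldiphenylsilyl ether of F6 | IC1=CCC[C@@]1(C)[C@H](CO[Si](c1ccccc1)(c1ccccc1)C(C)(C)C)C(=O)N1C(=O)OC[C@@H]1Cc1ccccc1
F8 | step 5 | diazoketone from 8 | IC1=CCC[C@@]1(C)[C@H](CO[Si](c1ccccc1)(c1ccccc1)C(C)(C)C)C(=O)C=[N+]=[N-]
F9 | step 5 | (diethoxyphosphoryl)acetate of hydroxymethyl ketone 11 | IC1=CCC[C@@]1(C)[C@H](CO[Si](c1ccccc1)(c1ccccc1)C(C)(C)C)C(=O)COC(=O)CP(=O)(OCC)OCC
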